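Ring A is numbered C1 (OMe), C2 (prenyl), C3 (OH), C4 (H), C5 (OH), C6 (CH2–CO–aryl); ring B is the 2,4-dihydroxyphenyl ring on the carbonyl group.
Cuts: first the bond from the carbonyl carbon to ring B (ring B aryllithium plus ring A arylacetaldehyde). Then, in one operation, the C1–O bond of the methoxy group and the C2–CH2 bond of the prenyl group.
Enabling feature: OMe and prenyl sit on the adjacent carbons C1 and C2, directly beside the C3 oxygen. A C1–C2 aryne of a 4-alkylresorcinol diether can therefore take both groups from one molecule of 3-methoxy-3-methylbut-1-ene, and the C3 oxygen decides which end receives the oxygen.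
Forward order: 2,4-dihydroxyphenylacetic acid is protected, reduced and silylated, turned into a mesityliodonium salt at C2 and taken through the aryne step. It is then oxidised to the aldehyde, joined to ring B, oxidised to the ketone and unmasked. Both benzene rings are bought and no ring is made.
Stereochemistry: the target is achiral and its alkene carries two identical methyl groups. The one carbinol stereocentre created on joining the rings forms as the racemate and is erased by oxidation.
Key step: step 8

Remark on the chemistry: the four building blocks marked as starting materials are taken as commercial. MOM stands for CH2OCH3 and TIPS for Si(iPr)3. The side-chain oxygen is carried as its TIPS ether throughout.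

Step 1
Reactants: 1 2,4-dihydroxyphenylacetic acid
Product: 2 methyl 2-(2,4-dihydroxyphenyl)acetate
Conditions: MeOH, H2SO4 (cat.), reflux
Reagents that add atoms: methanol, CO
Why: Fischer esterification in a large excess of methanol should outrun lactonisation onto the ortho phenol and removes the acidic proton before acetal protection and hydride reduction.

Step 2
Reactants: 2 methyl 2-(2,4-dihydroxyphenyl)acetate
Product: 3 methyl 2-[2,4-bis(methoxymethoxy)phenyl]acetate
Conditions: MOMCl, iPr2NEt, CH2Cl2, 0 °C to rt
Reagents that add atoms: chloromethyl methyl ether, COCCl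
Why: Williamson-type O-alkylation of both phenols is routine, and MOM is chosen because it withstands amide base, fluoride and aryllithium, cannot migrate to a neighbouring aryl anion as a silyl group would, and keeps the inductive pull of the C3 oxygen needed in step 8.

Step 3
Reactants: 3 methyl 2-[2,4-bis(methoxymethoxy)phenyl]acetate
Product: 4 2-[2,4-bis(methoxymethoxy)phenyl]ethanol
Conditions: LiAlH4, THF, 0 °C
Reagents that add atoms: none
Why: Hydride reduction of the ester to the primary alcohol leaves aryl MOM ethers untouched.

Step 4
Reactants: 4 2-[2,4-bis(methoxymethoxy)phenyl]ethanol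
Product: 5 {2-[2,4-bis(methoxymethoxy)phenyl]ethoxy}triisopropylsilane
Conditions: TIPSCl, imidazole, DMF, rt
Reagents that add atoms: triisopropylsilyl chloride, CC(C)[Si](Cl)(C(C)C)C(C)C
Why: Imidazole-promoted silylation is standard, and the TIPS ether is preferred to a smaller silyl ether because its shielded, weakly basic oxygen should neither close onto the neighbouring aryne carbon C1 (a five-membered ring) in step 8 nor be lost in the mildly acidic step 6.

Step 5
Reactants: 6 iodomesitylene
Product: 7 [hydroxy(tosyloxy)iodo]mesitylene
Conditions: mCPBA, TsOH·H2O, CH2Cl2/CF3CH2OH 1:1, rt; precipitation with Et2O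
Reagents that add atoms: 3-chloroperbenzoic acid, OOC(=O)c1cccc(Cl)c1; 4-toluenesulfonic acid monohydrate, Cc1ccc(S(=O)(=O)O)cc1.O
Why: Peracid oxidation of an iodoarene in the presence of TsOH is the usual one-pot entry to hydroxy(tosyloxy)iodanes (Koser-type reagents), and isolating crystalline 7 keeps peracid and free sulfonic acid away from the acetals of 5.

Step 6
Reactants: 5 {2-[2,4-bis(methoxymethoxy)phenyl]ethoxy}triisopropylsilane; 7 [hydroxy(tosyloxy)iodo]mesitylene
Product: 8 [2,4-bis(methoxymethoxy)-5-(2-triisopropylsilyloxyethyl)phenyl](mesityl)iodonium tosylate (iodine on C2 of ring A)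
Conditions: CF3CH2OH/CH2Cl2, 0 °C to rt; trituration with pentane/Et2O
Reagents that add atoms: none
Why: Dehydrative diaryliodonium synthesis, an electrophilic aromatic substitution of an electron-rich arene by a trivalent iodine electrophile in a fluoroalcohol, should take place at C2, which is para to the C5 ether and ortho to the C3 ether, because C4 is flanked by two MOM ethers and C1 is meta to both oxygens.

Step 7
Reactants: 9 2-methylbut-3-en-2-ol
Product: 10 3-methoxy-3-methylbut-1-ene
Conditions: KOH (powder), MeI, DMSO, rt; pentane extraction, distillation from CaH2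
Reagents that add atoms: iodomethane, CI
Why: Williamson methylation of the tertiary alkoxide occurs at oxygen without allylic transposition, and distillation from CaH2 keeps residual alcohol and water out of the aryne step.

Step 8
Reactants: 8 [2,4-bis(methoxymethoxy)-5-(2-triisopropylsilyloxyethyl)phenyl](mesityl)iodonium tosylate; 10 3-methoxy-3-methylbut-1-ene
Product: 13 triisopropyl{2-[2-methoxy-4,6-bis(methoxymethoxy)-3-(3-methylbut-2-enyl)phenyl]ethoxy}silane, via C1–C2 aryne 11 (not isolated), via oxonium aryl anion zwitterion 12 (not isolated)
Conditions: LiN(SiMe3)2 (1.5 equiv, added slowly), 10 (about 20 equiv)/toluene 1:1, rt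
Reagents that add atoms: none
Why: Proposed new method: LiN(SiMe3)2 removes the only hydrogen ortho to the iodonium centre (C1–H, since C3 carries OMOM and the mesityl ortho positions are methylated), and loss of iodomesitylene gives aryne 11, as in the known base-induced aryne generation from aryl(mesityl)iodonium salts. The inductively withdrawing C3 oxygen distorts the triple bond, so the ether oxygen of 10, present as co-solvent, should add at the distal carbon C1 while the charge builds up at C2 next to that oxygen, giving zwitterion 12. In 12 the atoms C2–C1–O–CMe2–CH=CH2 form a six-membered array, and a charge-accelerated [3,3] shift joins C2 to the terminal CH2, breaks the O–CMe2 bond and leaves OMe on C1 and the transposed (prenyl) chain on C2; a more dissociative ion-pair collapse at the unhindered allyl terminus would lead to the same product. The closest known reaction is the aryne aza-Claisen rearrangement of tertiary allylamines, and capture of arynes by ether oxygen is known from the opening of cyclic ethers. No ring closes and no stereocentre forms. The step needs regioselective addition to an unsymmetrical aryne, secured by the C3 OMOM group against the small steric bias of the C6 chain, and a rearrangement faster than proton transfer, which is favoured by a medium whose only proton source is HN(SiMe3)2, by the absence of an allylic C–H in 10 (no ene reaction) and by the non-nucleophilic TIPS-shielded side-chain oxygen.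

Step 9
Reactants: 13 triisopropyl{2-[2-methoxy-4,6-bis(methoxymethoxy)-3-(3-methylbut-2-enyl)phenyl]ethoxy}silane
Product: 14 2-[2-methoxy-4,6-bis(methoxymethoxy)-3-(3-methylbut-2-enyl)phenyl]ethanol
Conditions: Bu4NF, THF, 0 °C to rt
Reagents that add atoms: none
Why: Fluoride cleavage of the Si–O bond is selective for the silyl ether and leaves MOM ethers, the aryl methyl ether and the prenyl group untouched.

Step 10
Reactants: 14 2-[2-methoxy-4,6-bis(methoxymethoxy)-3-(3-methylbut-2-enyl)phenyl]ethanol
Product: 15 2-[2-methoxy-4,6-bis(methoxymethoxy)-3-(3-methylbut-2-enyl)phenyl]acetaldehyde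
Conditions: Dess–Martin periodinane, NaHCO3, CH2Cl2, 0 °C to rt
Reagents that add atoms: none
Why: Buffered Dess–Martin oxidation stops at the aldehyde, tolerates the trisubstituted alkene and the electron-rich ring, and gives the sensitive arylacetaldehyde cleanly enough to be used at once.

Step 11
Reactants: 16 4-bromoresorcinol
Product: 17 1-bromo-2,4-bis(methoxymethoxy)benzene
Conditions: MOMCl, iPr2NEt, CH2Cl2, 0 °C to rt
Reagents that add atoms: chloromethyl methyl ether, COCCl
Why: The same Williamson-type acetal protection as in step 2 masks both phenols of ring B so that the bromide can be lithiated and all four acetals can fall together at the end.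

Step 12
Reactants: 17 1-bromo-2,4-bis(methoxymethoxy)benzene; 15 2-[2-methoxy-4,6-bis(methoxymethoxy)-3-(3-methylbut-2-enyl)phenyl]acetaldehyde
Product: 19 racemic 1-[2,4-bis(methoxymethoxy)phenyl]-2-[2-methoxy-4,6-bis(methoxymethoxy)-3-(3-methylbut-2-enyl)phenyl]ethanol, via aryllithium 18 (not isolated)
Conditions: 17, n-BuLi, THF, −78 °C; then 15, −78 °C; H2O quench
Reagents that add atoms: none
Why: Bromine–lithium exchange at −78 °C is faster than MOM-directed deprotonation, and 1,2-addition of the chelated aryllithium to the aldehyde at low temperature should outrun enolisation; the new carbinol centre forms without control as the racemate and disappears in step 13.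

Step 13
Reactants: 19 racemic 1-[2,4-bis(methoxymethoxy)phenyl]-2-[2-methoxy-4,6-bis(methoxymethoxy)-3-(3-methylbut-2-enyl)phenyl]ethanol
Product: 20 1-[2,4-bis(methoxymethoxy)phenyl]-2-[2-methoxy-4,6-bis(methoxymethoxy)-3-(3-methylbut-2-enyl)phenyl]ethanone
Conditions: Dess–Martin periodinane, NaHCO3, CH2Cl2, 0 °C to rt
Reagents that add atoms: none
Why: Dess–Martin oxidation of the secondary benzylic alcohol gives the deoxybenzoin ketone, and the bicarbonate buffer protects the easily ionised electron-rich benzylic alcohol from the acetic acid released.

Step 14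
Reactants: 20 1-[2,4-bis(methoxymethoxy)phenyl]-2-[2-methoxy-4,6-bis(methoxymethoxy)-3-(3-methylbut-2-enyl)phenyl]ethanone
Product: 21 glicophenone
Conditions: HCl (1.25 M in MeOH), 0 °C to rt
Reagents that add atoms: none
Why: Acid-catalysed transacetalisation of aryl MOM ethers in methanol is the standard unmasking of prenylated polyphenols, and dilute acid at low temperature is chosen because the C3 phenol can add to the prenyl alkene and the C5 phenol can condense with the ketone, the latter being slowed by the hydrogen-bonded, electron-rich resorcinyl carbonyl group.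

Compound list
1 | 2,4-dihydroxyphenylacetic acid | OC(=O)Cc1ccc(O)cc1O | starting material
2 | methyl 2-(2,4-dihydroxyphenyl)acetate | COC(=O)Cc1ccc(O)cc1O | intermediate
3 | methyl 2-[2,4-bis(methoxymethoxy)phenyl]acetate | COC(=O)Cc1ccc(OCOC)cc1OCOC | intermediate
4 | 2-[2,4-bis(methoxymethoxy)phenyl]ethanol | OCCc1ccc(OCOC)cc1OCOC | intermediate
5 | {2-[2,4-bis(methoxymethoxy)phenyl]ethoxy}triisopropylsilane | CC(C)[Si](OCCc1ccc(OCOC)cc1OCOC)(C(C)C)C(C)C | intermediate
6 | iodomesitylene | Cc1cc(C)c(I)c(C)c1 | starting material
7 | [hydroxy(tosyloxy)iodo]mesitylene | Cc1cc(C)c(I(O)OS(=O)(=O)c2ccc(C)cc2)c(C)c1 | intermediate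
8 | [2,4-bis(methoxymethoxy)-5-(2-triisopropylsilyloxyethyl)phenyl](mesityl)iodonium tosylate | Cc1cc(C)c([I+]c2cc(CCO[Si](C(C)C)(C(C)C)C(C)C)c(OCOC)cc2OCOC)c(C)c1.Cc1ccc(S(=O)(=O)[O-])cc1 | intermediate
9 | 2-methylbut-3-en-2-ol | CC(C)(O)C=C | starting material
10 | 3-methoxy-3-methylbut-1-ene | COC(C)(C)C=C | intermediate
11 | C1–C2 aryne: 3,5-bis(methoxymethoxy)-6-(2-triisopropylsilyloxyethyl)benzyne | COCOC1=CC(OCOC)=C(CCO[Si](C(C)C)(C(C)C)C(C)C)C#C1 | intermediate
12 | zwitterion: methyl(2-methylbut-3-en-2-yl)aryloxonium on C1, aryl anion on C2 | C=CC(C)(C)[O+](C)c1[c-]c(OCOC)cc(OCOC)c1CCO[Si](C(C)C)(C(C)C)C(C)C | intermediate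
13 | triisopropyl{2-[2-methoxy-4,6-bis(methoxymethoxy)-3-(3-methylbut-2-enyl)phenyl]ethoxy}silane | COc1c(CC=C(C)C)c(OCOC)cc(OCOC)c1CCO[Si](C(C)C)(C(C)C)C(C)C | intermediate
14 | 2-[2-methoxy-4,6-bis(methoxymethoxy)-3-(3-methylbut-2-enyl)phenyl]ethanol | COc1c(CC=C(C)C)c(OCOC)cc(OCOC)c1CCO | intermediate
15 | 2-[2-methoxy-4,6-bis(methoxymethoxy)-3-(3-methylbut-2-enyl)phenyl]acetaldehyde | COc1c(CC=C(C)C)c(OCOC)cc(OCOC)c1CC=O | intermediate
16 | 4-bromoresorcinol | Oc1ccc(Br)c(O)c1 | starting material
17 | 1-bromo-2,4-bis(methoxymethoxy)benzene | COCOc1ccc(Br)c(OCOC)c1 | intermediate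
18 | 2,4-bis(methoxymethoxy)phenyllithium | [Li]c1ccc(OCOC)cc1OCOC | intermediate
19 | racemic 1-[2,4-bis(methoxymethoxy)phenyl]-2-[2-methoxy-4,6-bis(methoxymethoxy)-3-(3-methylbut-2-enyl)phenyl]ethanol | COc1c(CC=C(C)C)c(OCOC)cc(OCOC)c1CC(O)c1ccc(OCOC)cc1OCOC | intermediate
20 | 1-[2,4-bis(methoxymethoxy)phenyl]-2-[2-methoxy-4,6-bis(methoxymethoxy)-3-(3-methylbut-2-enyl)phenyl]ethanone | COc1c(CC=C(C)C)c(OCOC)cc(OCOC)c1CC(=O)c1ccc(OCOC)cc1OCOC | intermediate
21 | glicophenone, 1-(2,4-dihydroxyphenyl)-2-[4,6-dihydroxy-2-methoxy-3-(3-methylbut-2-enyl)phenyl]ethanone | COc1c(CC=C(C)C)c(O)cc(O)c1CC(=O)c1ccc(O)cc1O | target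

Total step count: 14. Longest linear sequence: 11 steps (1, 2, 3, 4, 6, 8, 9, 10, 12, 13, 14).

Steps most likely to fail

Step 8.
- The hindered, weakly nucleophilic ether oxygen may lose the aryne to amide or amine nitrogen.
- The C6 chain may push part of the addition to C2.
- The zwitterion may collapse by proton transfer before the allyl shift. The proton can come from a gem-dimethyl group, with loss of isoprene, or from the O-methyl group, followed by a [2,3] shift.

The fallback makes the same two bonds one after the other by known reactions. It sets out from 8 and uses alcohol 9 in place of ether 10. The aryne is generated with LiN(SiMe3)2 in toluene in the presence of the lithium alkoxide of 9. Alkoxide addition to the aryne at C1 and protonation at C2 should give the C1 1,1-dimethylallyl aryl ether F1. Heating in N,N-diethylaniline at about 160 °C brings about the aromatic Claisen rearrangement into the only free ortho position, C2, and gives the C1 phenol with the C2 prenyl group F2. Methylation with MeI and K2CO3 in acetone comes back to the route at 13.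

Step 14. The Brønsted acid may drive two cyclisations of the liberated phenols. The C3 hydroxyl can add to the prenyl double bond, closing a chroman. The C5 hydroxyl can cyclodehydrate onto the ketone, closing a benzofuran. The fallback replaces acid solvolysis by a protecting-group exchange and sets out from 20. Et3SiOTf and 2,2'-bipyridyl in CH2Cl2 at 0 °C to rt convert aryl MOM ethers directly into aryl silyl ethers under nearly neutral conditions and should give the tetrakis(triethylsilyl) ether of glicophenone F3. Any silyl enol ether formed at the ketone is cleaved in the next operation. Acetic acid-buffered Bu4NF in THF at 0 °C then gives the target 21.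

Step 6. The acetals or the silyl ether may be lost in the acidic fluoroalcohol medium. One-electron oxidation of the very electron-rich ring may lead to oxidative coupling instead of carbon–iodine bond formation. The lipophilic salt may also resist precipitation. The fallback fixes the position by a metal handle and sets out from 5. NBS in MeCN at 0 °C brominates C2 and gives the C2 aryl bromide F4. Bromine–lithium exchange with n-BuLi in THF at −78 °C followed by Bu3SnCl gives the C2 tributylstannane F5. Ipso-destannylation with 7 in CH2Cl2 at rt, without fluoroalcohol, comes back to the route at 8.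

Further compounds
F1 | step 8 | triisopropyl{2-[2,4-bis(methoxymethoxy)-6-(2-methylbut-3-en-2-yloxy)phenyl]ethoxy}silane | C=CC(C)(C)Oc1cc(OCOC)cc(OCOC)c1CCO[Si](C(C)C)(C(C)C)C(C)C
F2 | step 8 | 3,5-bis(methoxymethoxy)-2-(3-methylbut-2-enyl)-6-(2-triisopropylsilyloxyethyl)phenol | Oc1c(CC=C(C)C)c(OCOC)cc(OCOC)c1CCO[Si](C(C)C)(C(C)C)C(C)C
F3 | step 14 | glicophenone tetrakis(triethylsilyl) ether | COc1c(CC=C(C)C)c(O[Si](CC)(CC)CC)cc(O[Si](CC)(CC)CC)c1CC(=O)c1ccc(O[Si](CC)(CC)CC)cc1O[Si](CC)(CC)CC
F4 | step 6 | {2-[5-bromo-2,4-bis(methoxymethoxy)phenyl]ethoxy}triisopropylsilane | COCOc1cc(OCOC)c(CCO[Si](C(C)C)(C(C)C)C(C)C)cc1Br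
F5 | step 6 | {2-[2,4-bis(methoxymethoxy)-5-(tributylstannyl)phenyl]ethoxy}triisopropylsilane | CCCC[Sn](CCCC)(CCCC)c1cc(CCO[Si](C(C)C)(C(C)C)C(C)C)c(OCOC)cc1OCOC
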